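**Retrosynthetic overview**
1. Numbering follows 6H-isochromen-6-one (C-1, O-2, C-3 to C-8a; side chain C-1' to C-7'). Target 21 comes from acid unmasking of 20, and 20 from C-5 chlorination of the des-chloro core 19.
2. Core 19 is cut at C-4a–C-8a and C-3–C-4 (together with C-3–C-1' and O-2–C-1) in one palladium domino of the acyclic bromo enol ether/alkynyl ketone 8, CO and dienylstannane 16. Ring A (the carbocycle) closes first by 6-exo-dig carbopalladation, the pyran ring second by oxa-6π closure and loss of methanol.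
3. Enabling feature: the pyran ring is a cyclodehydrated (Z)-2-ene-1,5-dicarbonyl unit, with C-1 (formyl level) and C-3 (ketone level) joined through the C-1=C-8a–C-4a=C-4 diene. CO supplies C-3 and O-2, and the C-5 hydrogens next to the C-6 ketone let the 1-methoxy pseudo-base collapse to the neutral 6H-isochromen-6-one.
4. Fragment 8: C-6/C-7/C-8/C-8a and both ring stereocentres are bought as 2-C-methyl-D-erythrono-1,4-lactone 1 (cis-diol kept as acetonide); C-1 comes from methoxymethylenation, C-5/C-4a/C-4 from propargylation of the C-6 amide.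
5. Fragment 16: C-5' is bought as (S)-α-methyl-γ-butyrolactone 9; C-3'=C-4' comes from a Wittig reaction, C-1'=C-2' from a Takai olefination.

Key step: step 12

Remark: 1 and 9 are taken as purchasable chiral-pool lactones, and the enol-ether geometry in 5, 7, 8 and 17 is left open because C-1 passes through an sp3 acetal stage (18) before its final double bond forms.

Step 1
Reactants: 1 2-C-methyl-D-erythrono-1,4-lactone
Product: 2 2,3-O-isopropylidene-2-C-methyl-D-erythrono-1,4-lactone
Conditions: 2,2-dimethoxypropane, TsOH (cat.), acetone, rt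
Reagents that add atoms: 2,2-dimethoxypropane COC(C)(C)OC
Why: Acid-catalysed transacetalization should tie the cis-diol (future C-7/C-8) into a cis-fused dioxolane without touching either stereocentre.

Step 2
Reactants: 2 2,3-O-isopropylidene-2-C-methyl-D-erythrono-1,4-lactone
Product: 3 (4R,5R)-5-(hydroxymethyl)-N-methoxy-N,2,2,4-tetramethyl-1,3-dioxolane-4-carboxamide
Conditions: MeNHOMe·HCl, i-PrMgCl, THF, −20 to 0 °C
Reagents that add atoms: N,O-dimethylhydroxylamine hydrochloride CNOC.Cl
Why: Aminolysis of the strained bicyclic lactone by the magnesium amide should give the N-methoxy-N-methylamide (future C-6) and free the C-8a primary alcohol, with no bond to a stereocentre broken.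

Step 3
Reactants: 3 (4R,5R)-5-(hydroxymethyl)-N-methoxy-N,2,2,4-tetramethyl-1,3-dioxolane-4-carboxamide
Product: 4 (4R,5S)-5-formyl-N-methoxy-N,2,2,4-tetramethyl-1,3-dioxolane-4-carboxamide
Conditions: TEMPO (cat.), PhI(OAc)2, CH2Cl2, rt
Reagents that add atoms: none
Why: Oxoammonium (TEMPO) oxidation of the primary alcohol stops at the aldehyde under non-basic conditions, which should leave the α-alkoxy centre (future C-8) unepimerized; the descriptor changes only through CIP priorities.

Step 4
Reactants: 4 (4R,5S)-5-formyl-N-methoxy-N,2,2,4-tetramethyl-1,3-dioxolane-4-carboxamide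
Product: 5 (4R,5R)-N-methoxy-5-(2-methoxyethenyl)-N,2,2,4-tetramethyl-1,3-dioxolane-4-carboxamide (E/Z mixture)
Conditions: Ph3P(CH2OMe)Cl, KN(SiMe3)2, THF, 0 °C; then 4, −78 to 0 °C
Reagents that add atoms: (methoxymethyl)triphenylphosphonium chloride COC[P+](c1ccccc1)(c1ccccc1)c1ccccc1.[Cl-]
Why: Wittig methoxymethylenation adds C-1 as an enol ether while the N-methoxy-N-methylamide is inert to the ylide, and low temperature should protect the α-alkoxy aldehyde from epimerization.

Step 5
Reactants: 5 (4R,5R)-N-methoxy-5-(2-methoxyethenyl)-N,2,2,4-tetramethyl-1,3-dioxolane-4-carboxamide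
Product: 7 (4R,5S)-5-(1-bromo-2-methoxyethenyl)-N-methoxy-N,2,2,4-tetramethyl-1,3-dioxolane-4-carboxamide, via dibromide 6 (not isolated)
Conditions: Br2, CH2Cl2, −78 °C; then DBU, −78 °C to rt
Reagents that add atoms: bromine BrBr
Why: Bromine addition to the enol ether followed by dehydrobromination of the labile α-bromo ether (the sequence used to make 2-bromoglycals) should put the halogen on C-8a; the two transient CBr centres of 6 form as a mixture and are erased on elimination.

Step 6
Reactants: 7 (4R,5S)-5-(1-bromo-2-methoxyethenyl)-N-methoxy-N,2,2,4-tetramethyl-1,3-dioxolane-4-carboxamide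
Product: 8 1-[(4R,5S)-5-(1-bromo-2-methoxyethenyl)-2,2,4-trimethyl-1,3-dioxolan-4-yl]but-3-yn-1-one
Conditions: propargyl bromide, Mg, HgCl2 (cat.), Et2O, 0 °C; then 7, THF, −78 °C; cold aq. NH4Cl
Reagents that add atoms: propargyl bromide (delivered as allenylmagnesium bromide) C#CCBr
Why: Grignard addition to the N-methoxy-N-methylamide gives a chelated tetrahedral intermediate that prevents over-addition and keeps the base-sensitive β,γ-alkynyl ketone masked until the cold neutral quench; the allenyl reagent reacts with propargyl transposition.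

Step 7
Reactants: 9 (S)-α-methyl-γ-butyrolactone
Product: 11 (2S)-4-[(tert-butyldimethylsilyl)oxy]-N-methoxy-N,2-dimethylbutanamide, via hydroxy amide 10 (not isolated)
Conditions: MeNHOMe·HCl, i-PrMgCl, THF, −20 °C; then TBSCl, imidazole, DMF, 0 °C to rt
Reagents that add atoms: N,O-dimethylhydroxylamine hydrochloride CNOC.Cl; tert-butyldimethylsilyl chloride CC(C)(C)[Si](C)(C)Cl
Why: Lactone aminolysis followed by immediate silylation of the crude hydroxy amide (which forestalls relactonization) should deliver the protected N-methoxy-N-methylamide with the bought C-5' centre untouched.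

Step 8
Reactants: 11 (2S)-4-[(tert-butyldimethylsilyl)oxy]-N-methoxy-N,2-dimethylbutanamide
Product: 12 (2S)-4-[(tert-butyldimethylsilyl)oxy]-2-methylbutanal
Conditions: i-Bu2AlH, THF, −78 °C
Reagents that add atoms: none
Why: Hydride reduction of the N-methoxy-N-methylamide stops at the chelated hemiaminal, so the aldehyde is released only on work-up and the α-methyl centre should not epimerize at −78 °C.

Step 9
Reactants: 12 (2S)-4-[(tert-butyldimethylsilyl)oxy]-2-methylbutanal
Product: 13 (2E,4S)-6-[(tert-butyldimethylsilyl)oxy]-2,4-dimethylhex-2-enal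
Conditions: 2-(triphenylphosphoranylidene)propanal, toluene, 80 °C
Reagents that add atoms: 2-(triphenylphosphoranylidene)propanal CC(C=O)=P(c1ccccc1)(c1ccccc1)c1ccccc1
Why: A Wittig reaction with the stabilized formyl ylide should give the (E)-trisubstituted enal (C-3'=C-4') under thermodynamic control of oxaphosphetane formation.

Step 10
Reactants: 13 (2E,4S)-6-[(tert-butyldimethylsilyl)oxy]-2,4-dimethylhex-2-enal
Product: 14 tert-butyl{[(3S,4E,6E)-7-iodo-3,5-dimethylhepta-4,6-dien-1-yl]oxy}dimethylsilane
Conditions: CHI3, CrCl2, THF, 0 °C to rt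
Reagents that add atoms: iodoform IC(I)I
Why: Takai olefination through the geminal dichromium species should add C-1' as an (E)-iodoalkene.

Step 11
Reactants: 14 tert-butyl{[(3S,4E,6E)-7-iodo-3,5-dimethylhepta-4,6-dien-1-yl]oxy}dimethylsilane
Product: 16 tert-butyldimethyl{[(3S,4E,6E)-3,5-dimethyl-7-(tributylstannyl)hepta-4,6-dien-1-yl]oxy}silane, via dienyllithium 15 (not isolated)
Conditions: t-BuLi (2 equiv), Et2O, −78 °C; then Bu3SnCl, −78 °C to rt
Reagents that add atoms: tributyltin chloride CCCC[Sn](Cl)(CCCC)CCCC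
Why: Iodine–lithium exchange and stannylation both proceed with retention of alkene geometry, so the (1E,3E)-diene should be carried over intact.

Step 12
Reactants: 8 1-[(4R,5S)-5-(1-bromo-2-methoxyethenyl)-2,2,4-trimethyl-1,3-dioxolan-4-yl]but-3-yn-1-one; 16 tert-butyldimethyl{[(3S,4E,6E)-3,5-dimethyl-7-(tributylstannyl)hepta-4,6-dien-1-yl]oxy}silane
Product: 19 (7R,8R)-7,8-O-isopropylidene-protected 3-[(1E,3E,5S)-7-(tert-butyldimethylsilyloxy)-3,5-dimethylhepta-1,3-dienyl]-7,8-dihydroxy-7-methyl-7,8-dihydro-6H-isochromen-6-one, via trienone 17 (not isolated), via 1-methoxy-1H-isochromenone 18 (not isolated)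
Conditions: Pd(PPh3)4 (10 mol %), CO (1 atm), 16 (1.2 equiv), 1,4-dioxane, 80 °C; then PPTS (cat.), rt
Reagents that add atoms: carbon monoxide [C-]#[O+]
Why: Zerovalent palladium inserts into the C-8a–Br bond, the alkenylpalladium adds syn across the tethered terminal alkyne (6-exo-dig, closing carbocyclic ring A and forming C-4a–C-8a), the dienylpalladium at C-4 inserts CO (forming C-4–C-3) and the acylpalladium is captured by Stille transmetalation and reductive elimination with 16 (C-3–C-1'); the closest known reaction type is the cyclic carbopalladation–carbonylation–cross-coupling domino of 2-halo-1-en-7-ynes and of 2-bromoglycal-type enol ethers. The syn addition places the acyl group cis to C-8a, so trienone 17 is a (Z)-1-oxatriene that closes the pyran ring by thermal disrotatory 6π-oxa-electrocyclization to 18, and the C-5 hydrogens α to the C-6 ketone then allow vinylogous loss of methanol (PPTS) to the neutral chromophore 19. No lasting stereocentre is created (C-1 of 18 is transient), and C-7/C-8 are spectators whose cis-fused acetonide holds the two chain ends syn for ring A closure. The step needs alkyne insertion before carbonylation and carbonylative rather than direct coupling: the four-atom tether makes the 6-exo-dig insertion fast and irreversible, CO insertion at the hindered C-8a palladium is reversible and its transmetalation slow, and 1 atm CO with a slowly transmetalating stannane favours capture at the acyl stage. Base-free conditions should keep the β,γ-alkynyl ketone from isomerizing to the allenone and suppress O-acylation of the C-6 enol.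

Step 13
Reactants: 19 protected des-chloro core
Product: 20 (7R,8R)-5-chloro derivative of 19
Conditions: NCS, MeCN, 0 °C to rt
Reagents that add atoms: N-chlorosuccinimide ClN1C(=O)CCC1=O
Why: Electrophilic chlorination should occur at C-5, the α-carbon of the doubly vinylogous ester, because attack there passes through an aromatic pyrylium σ-complex, as in the known C-5 halogenation of azaphilones.

Step 14
Reactants: 20 (7R,8R)-5-chloro-7,8-O-isopropylidene silyl ether
Product: 21 (7R,8R)-5-chloro-7,8-dihydroxy-3-[(1E,3E,5S)-7-hydroxy-3,5-dimethylhepta-1,3-dien-1-yl]-7-methyl-7,8-dihydro-6H-isochromen-6-one (target)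
Conditions: TFA/H2O/THF, 0 °C to rt
Reagents that add atoms: none
Why: Acid hydrolysis cleaves the acetal at the isopropylidene carbon and the primary silyl ether at silicon, so no C–O bond at C-7, C-8 or C-7' is broken and all three stereocentres should be retained.

**Compound list**
1 | 2-C-methyl-D-erythrono-1,4-lactone, (3R,4R)-3,4-dihydroxy-3-methyloxolan-2-one | C[C@@]1(O)[C@H](O)COC1=O | starting material
2 | 2,3-O-isopropylidene-2-C-methyl-D-erythrono-1,4-lactone, (3aR,6aR)-2,2,3a-trimethyldihydrofuro[3,4-d][1,3]dioxol-4(3aH)-one | C[C@@]12OC(C)(C)O[C@@H]1COC2=O | intermediate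
3 | (4R,5R)-5-(hydroxymethyl)-N-methoxy-N,2,2,4-tetramethyl-1,3-dioxolane-4-carboxamide | C[C@]1(OC(C)(C)O[C@@H]1CO)C(=O)N(C)OC | intermediate
4 | (4R,5S)-5-formyl-N-methoxy-N,2,2,4-tetramethyl-1,3-dioxolane-4-carboxamide | C[C@]1(OC(C)(C)O[C@@H]1C=O)C(=O)N(C)OC | intermediate
5 | (4R,5R)-N-methoxy-5-(2-methoxyethenyl)-N,2,2,4-tetramethyl-1,3-dioxolane-4-carboxamide (E/Z mixture) | C[C@]1(OC(C)(C)O[C@@H]1C=COC)C(=O)N(C)OC | intermediate
6 | (4R,5S)-5-(1,2-dibromo-2-methoxyethyl)-N-methoxy-N,2,2,4-tetramethyl-1,3-dioxolane-4-carboxamide (mixture at the two CBr centres) | C[C@]1(OC(C)(C)O[C@@H]1C(Br)C(Br)OC)C(=O)N(C)OC | intermediate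
7 | (4R,5S)-5-(1-bromo-2-methoxyethenyl)-N-methoxy-N,2,2,4-tetramethyl-1,3-dioxolane-4-carboxamide | C[C@]1(OC(C)(C)O[C@@H]1C(Br)=COC)C(=O)N(C)OC | intermediate
8 | 1-[(4R,5S)-5-(1-bromo-2-methoxyethenyl)-2,2,4-trimethyl-1,3-dioxolan-4-yl]but-3-yn-1-one | C[C@]1(OC(C)(C)O[C@@H]1C(Br)=COC)C(=O)CC#C | intermediate
9 | (S)-α-methyl-γ-butyrolactone, (3S)-3-methyloxolan-2-one | C[C@H]1CCOC1=O | starting material
10 | (2S)-4-hydroxy-N-methoxy-N,2-dimethylbutanamide | C[C@@H](CCO)C(=O)N(C)OC | intermediate
11 | (2S)-4-[(tert-butyldimethylsilyl)oxy]-N-methoxy-N,2-dimethylbutanamide | C[C@@H](CCO[Si](C)(C)C(C)(C)C)C(=O)N(C)OC | intermediate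
12 | (2S)-4-[(tert-butyldimethylsilyl)oxy]-2-methylbutanal | C[C@@H](CCO[Si](C)(C)C(C)(C)C)C=O | intermediate
13 | (2E,4S)-6-[(tert-butyldimethylsilyl)oxy]-2,4-dimethylhex-2-enal | O=C/C(C)=C/[C@@H](C)CCO[Si](C)(C)C(C)(C)C | intermediate
14 | tert-butyl{[(3S,4E,6E)-7-iodo-3,5-dimethylhepta-4,6-dien-1-yl]oxy}dimethylsilane | I/C=C/C(C)=C/[C@@H](C)CCO[Si](C)(C)C(C)(C)C | intermediate
15 | (1E,3E,5S)-7-[(tert-butyldimethylsilyl)oxy]-3,5-dimethylhepta-1,3-dienyllithium | [Li]/C=C/C(C)=C/[C@@H](C)CCO[Si](C)(C)C(C)(C)C | intermediate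
16 | tert-butyldimethyl{[(3S,4E,6E)-3,5-dimethyl-7-(tributylstannyl)hepta-4,6-dien-1-yl]oxy}silane | CCCC[Sn](CCCC)(CCCC)/C=C/C(C)=C/[C@@H](C)CCO[Si](C)(C)C(C)(C)C | intermediate
17 | domino trienone: (7R,8R)-7,8-O-isopropylidene ring-A cyclohexanone (C-6 ketone, C-5 H2) with exocyclic C-8a=C-1H(OMe) and (Z)-C-4a=C-4H–C-3(=O)–[(1E,3E,5S)-7-(tert-butyldimethylsilyloxy)-3,5-dimethylhepta-1,3-dienyl] | COC=C1[C@H]2OC(C)(C)O[C@@]2(C)C(=O)C/C1=C/C(=O)/C=C/C(C)=C/[C@@H](C)CCO[Si](C)(C)C(C)(C)C | intermediate
18 | (7R,8R)-1-methoxy-7,8-O-isopropylidene-7,8-dihydroxy-7-methyl-3-[(1E,3E,5S)-7-(tert-butyldimethylsilyloxy)-3,5-dimethylhepta-1,3-dienyl]-7,8-dihydro-1H-isochromen-6(5H)-one (C-1 epimers) | COC1OC(/C=C/C(C)=C/[C@@H](C)CCO[Si](C)(C)C(C)(C)C)=CC2=C1[C@H]3OC(C)(C)O[C@@]3(C)C(=O)C2 | intermediate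
19 | (7R,8R)-7,8-O-isopropylidene-7,8-dihydroxy-7-methyl-3-[(1E,3E,5S)-7-(tert-butyldimethylsilyloxy)-3,5-dimethylhepta-1,3-dienyl]-7,8-dihydro-6H-isochromen-6-one | CC(/C=C/C1=CC2=CC(=O)[C@]3(C)OC(C)(C)O[C@@H]3C2=CO1)=C\[C@@H](C)CCO[Si](C)(C)C(C)(C)C | intermediate
20 | (7R,8R)-5-chloro-7,8-O-isopropylidene-7,8-dihydroxy-7-methyl-3-[(1E,3E,5S)-7-(tert-butyldimethylsilyloxy)-3,5-dimethylhepta-1,3-dienyl]-7,8-dihydro-6H-isochromen-6-one | CC(/C=C/C1=CC2=C(Cl)C(=O)[C@]3(C)OC(C)(C)O[C@@H]3C2=CO1)=C\[C@@H](C)CCO[Si](C)(C)C(C)(C)C | intermediate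
21 | (7R,8R)-5-chloro-7,8-dihydroxy-3-[(1E,3E,5S)-7-hydroxy-3,5-dimethylhepta-1,3-dien-1-yl]-7-methyl-7,8-dihydro-6H-isochromen-6-one | CC(/C=C/C1=CC2=C(Cl)C(=O)[C@](C)(O)[C@H](O)C2=CO1)=C\[C@@H](C)CCO | target

**Step count and risks**
Total step count: 14. Longest linear sequence: 9 (steps 1–6, then 12–14).

Most likely to fail, in order:

Step 12. What may go wrong: carbonylation or cross-coupling of the C-8a alkenylpalladium before it has inserted the alkyne, direct non-carbonylative coupling at C-4, or capture of the acylpalladium by the enol oxygen of the C-6 ketone. The fallback sets out from 8 and returns at 19 without CO. Heating 8 with tributyl(1-ethoxyvinyl)stannane and Pd(PPh3)4 in toluene at 90 °C should give, by the same 6-exo-dig carbopalladation followed by plain Stille capture, the ethoxy diene F1. Mild aqueous acid (PPTS, wet acetone) hydrolyses its ethoxyvinyl group to the methyl ketone, which closes and loses methanol exactly as 17 does, giving the 3-methyl core F2. Deprotonation of the C-3 methyl group of F2 with LiN(SiMe3)2 at −78 °C and vinylogous aldol addition to enal 13 gives the aldol adduct F3. Mesylation and elimination (MsCl, Et3N, then DBU) install the (E)-C-1'=C-2' bond and deliver 19.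

Step 6. What may go wrong: isomerization of the β,γ-alkynyl ketone to the allenyl ketone during addition or quench, allenyl instead of propargyl transfer, or no addition to the hindered amide. The fallback sets out from 7 and returns at 8. Reduction of 7 with i-Bu2AlH at −78 °C gives the aldehyde F4. Barbier propargylation (propargyl bromide, Zn, THF/aq. NH4Cl) gives the homopropargylic alcohol F5 as a C-6 epimer mixture, which is of no consequence. Oxidation with Dess–Martin periodinane buffered with NaHCO3 gives 8 under neutral conditions.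

Step 5. What may go wrong: participation of the neighbouring amide oxygen at the bromonium/oxocarbenium stage with loss of the amide, or dehydrobromination in the wrong direction. The fallback sets out from 5 and returns at 7. Bromo-methoxylation of 5 with NBS in methanol at −20 °C, where solvent capture of the oxocarbenium ion should outrun the amide, gives the α-bromo dimethyl acetal F6. Acetal-to-enol-ether elimination with Me3SiOTf and i-Pr2NEt in CH2Cl2 then gives 7.

Further compounds
F1 | step 12 | ethoxy diene: (7R,8R)-7,8-O-isopropylidene ring-A cyclohexanone with exocyclic C-8a=C-1H(OMe) and (Z)-C-4a=C-4H–C-3(OEt)=CH2 | COC=C1[C@H]2OC(C)(C)O[C@@]2(C)C(=O)C/C1=C/C(=C)OCC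
F2 | step 12 | (7R,8R)-7,8-O-isopropylidene-7,8-dihydroxy-3,7-dimethyl-7,8-dihydro-6H-isochromen-6-one | CC1=CC2=CC(=O)[C@]3(C)OC(C)(C)O[C@@H]3C2=CO1
F3 | step 12 | aldol adduct: 3-[(3E,5S)-7-(tert-butyldimethylsilyloxy)-2-hydroxy-3,5-dimethylhept-3-enyl] analogue of 19 (C-2' epimers) | C/C(=C\[C@@H](C)CCO[Si](C)(C)C(C)(C)C)C(O)CC1=CC2=CC(=O)[C@]3(C)OC(C)(C)O[C@@H]3C2=CO1
F4 | step 6 | (4R,5S)-5-(1-bromo-2-methoxyethenyl)-2,2,4-trimethyl-1,3-dioxolane-4-carbaldehyde | C[C@]1(OC(C)(C)O[C@@H]1C(Br)=COC)C=O
F5 | step 6 | 1-[5-(1-bromo-2-methoxyethenyl)-2,2,4-trimethyl-1,3-dioxolan-4-yl]but-3-yn-1-ol (ring centres as in 7, carbinol epimers) | C[C@]1(OC(C)(C)O[C@@H]1C(Br)=COC)C(O)CC#C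
F6 | step 5 | 5-(1-bromo-2,2-dimethoxyethyl)-N-methoxy-N,2,2,4-tetramethyl-1,3-dioxolane-4-carboxamide (ring centres as in 5, CBr epimers) | C[C@]1(OC(C)(C)O[C@@H]1C(Br)C(OC)OC)C(=O)N(C)OC
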